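- Maple holds 3.53 times the D of larch, yet at 8.00 min its E reads 20.1% against 22.2%, so the way to E does not speed up with D. I therefore follow one Z molecule at a fork: it goes through L to E at a rate free of D, or it meets D and becomes J at a rate proportional to D.

| flask | Z | D | remark | time |
|---|---|---|---|---|
| larch | 0.46 M | 0.19 M | run made earlier |  |
| maple | 0.46 M | 0.67 M | run made earlier |  |
| zeta | 0.46 M | 0.250 M |  | 3.0 h |
| epsilon | 0.46 M | 0.400 M |  | 3.0 h |
| eta | 0.46 M | 0.600 M |  | 3.0 h |
| theta | 0.46 M | 1.00 M |  | 3.0 h |
| delta | 0.46 M | 1.50 M |  | 3.0 h |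

| run | time / min | E / % |
|---|---|---|
| larch | 8.00 | 22.2 |
| larch | 25.0 | 32.7 |
| larch | 40.0 | 32.9 |
| larch | 60.0 | 32.7 |
| larch | 90.0 | 32.3 |
| maple | 8.00 | 20.1 |
| maple | 15.0 | 28.1 |
| maple | 25.0 | 34.5 |
| maple | 50.0 | 38.2 |
| maple | 90.0 | 39.4 |

(scatter of a reading: 0.5 percentage points)
* amount of E at the end, in percent of the Z charged for zeta, epsilon, eta, theta, delta, in this order
* how that number moves from the first to the last of them (falls all the way / rises, then falls / rises all the way / falls, then rises / hardly changes)

- Let d be the D left as a fraction of the Z charge, δ its charged value, and y the E as a fraction of that charge. The odds of J over E are b·d, and b is the fork number, a selectivity factor. Each E and each J takes one D.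
- I take the larch level of 32.9% to mark d near zero, so y is ln(1+bδ)/b. That reading gives b = 1.35, with the scatter of 0.5 percentage points in it.
- The curve of y against δ starts with a slope of 1, one E per D, and bends along that logarithm: zeta, at δ = 0.543, gives 40.7%, and epsilon gives 57.5%.
- Maple's level of 39.4%, put through the same fork, leaves 9.30% of Z for X. I carry that share over as an estimate, which puts the knee, where D stops being the limiting reagent, at δ = 0.907.
- Beyond that estimated knee, I reckon E as the logarithm of the ratio of 1+bδ to 1+b(δ−0.907), over b. This gives 43.4% for eta, 27.6% for theta and 19.0% for delta.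
- The forecast, holding that “Larch stops abruptly because D runs out”, gives 40.5%, 53%, 43%, 28%, 20% (rises, then falls), so at epsilon it stands below my 57.5%.
- The flasks give 41.1%, 52.9%, 42.7%, 30.4%, 22.2%: rises, then falls.

    Z ⇌ L (K = 0.0720, k = 6.87 × 10⁻⁴ s⁻¹)
    Z + D → J (k = 0.00168 M⁻¹ s⁻¹)
    D + L → E (k = 0.971 M⁻¹ s⁻¹)
    2 Z → X (k = 6.93 × 10⁻⁴ M⁻¹ s⁻¹)
    D ⇌ Q (K = 0.900, k = 7.98 × 10⁻⁵ s⁻¹)

- Zeta holds 41.1% of E against my 40.7% from a b read on larch; its D is under a fiftieth of its charge by 0.415 h, and at 3.00 h the path of D to E still runs 41 times its path to J. Epsilon, with Z at 0.10% of its charge and D at 4.5% of its own left, holds X at 21.5%, more than my 9.30%, and E at 52.9%, less than my 57.5%; the row turns at δ = 0.809, below my 0.907, and on theta, with b again, E stands at 30.4% against my 27.6%, beside J at 56.9%.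

(The earlier runs and the new flask were computed for substances that don't exist; scatter was added.)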